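**Retrosynthetic overview**

- Isogmelinol is taken back to its C1 epimer (acid equilibration of the benzylic ether carbon C1) and then to the C6 lactone of the silyl-protected bicycle (C6 carbonyl to CH2).
- Ring A (C1–O2–C3–C3a–C6a) is opened at the C6a–C1 bond. This bond joins the lactone α-carbon C6a to the benzylic ether carbon C1, whose C–H bond is activated by O2 and by the dimethoxyphenyl ring, so a rhodium carbenoid at C6a can insert into it; the route rests on this feature.
- The α-diazo lactone (ring B, C3a–C4–O5–C6–C6a) comes from a 4-hydroxy-γ-lactone by silylation and diazo transfer at C6a.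
- That lactone is cut at C3a–C6a (acetate aldol on an α-hydroxy ketone, controlled by the C4 alkoxide chelate) and the ketone at C3a–C3 (veratryloxymethyllithium plus an (R)-mandelic Weinreb amide).
- Order of ring formation: ring B (lactone) in step 6, ring A in step 9.

Key step: step 9

Remark: the furo[3,4-c]furan atom numbers (C1 and C4 aryl carbons, O2, O5, C3 and C6 methylenes, C3a carbinol bridgehead, C6a CH bridgehead) are used for all intermediates; exo means cis to H-6a and the C3a oxygen, and the target SMILES has both aryl groups exo, (1S,3aS,4R,6aR).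

Remark: in insertions of this kind the C1 aryl group is expected to emerge endo, not exo; the route is therefore written for the C1-endo series and C1 is inverted in step 13, where any exo material from step 9 converges as well.

**Step 1**
Reactants: 1 veratrole, 2 ethyl chlorooxoacetate
Product: 3 ethyl 2-(3,4-dimethoxyphenyl)-2-oxoacetate
Conditions: AlCl3, CH2Cl2, 0 °C
Reagents that add atoms: none
Why: Friedel–Crafts acylation, in which the acid chloride end of 2 gives the acylium ion and veratrole reacts para to a methoxy group, its only unhindered strongly activated position.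

**Step 2**
Reactants: 3 ethyl 2-(3,4-dimethoxyphenyl)-2-oxoacetate
Product: 4 ethyl (R)-2-(3,4-dimethoxyphenyl)-2-hydroxyacetate
Conditions: RuCl[(S,S)-TsDPEN](p-cymene) (1 mol %), HCO2H/Et3N (5:2), DMF, rt
Reagents that add atoms: none
Why: Asymmetric transfer hydrogenation of an aryl ketone, in which the (S,S) catalyst should deliver hydride to the same face as in acetophenone-type ketones (ester in the place of the alkyl group), which corresponds to the (R)-carbinol that becomes C4; the enantiomeric purity can be raised by crystallisation of 5.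

**Step 3**
Reactants: 4 ethyl (R)-2-(3,4-dimethoxyphenyl)-2-hydroxyacetate
Product: 5 (R)-2-(3,4-dimethoxyphenyl)-2-hydroxy-N-methoxy-N-methylacetamide
Conditions: MeNH(OMe)·HCl, i-PrMgCl (excess), THF, −20 to 0 °C
Reagents that add atoms: N,O-dimethylhydroxylamine hydrochloride CNOC.Cl
Why: Aminolysis of the ester by the chloromagnesium amide of N,O-dimethylhydroxylamine (Weinreb amide formation), with the hydroxyl held as its magnesium alkoxide so that the α-C–H is not deprotonated and C4 is kept.

**Step 4**
Reactants: 6 3,4-dimethoxybenzyl alcohol, 7 tributyl(iodomethyl)stannane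
Product: 8 tributyl{[(3,4-dimethoxybenzyl)oxy]methyl}stannane
Conditions: NaH, THF/DMF, 0 °C to rt
Reagents that add atoms: none
Why: Williamson ether synthesis, the sodium alkoxide of 6 displacing iodide from the primary carbon next to tin (SN2), which gives the tin precursor of the α-alkoxy carbanion.

**Step 5**
Reactants: 5 (R)-2-(3,4-dimethoxyphenyl)-2-hydroxy-N-methoxy-N-methylacetamide, 8 tributyl{[(3,4-dimethoxybenzyl)oxy]methyl}stannane
Product: 10 (R)-1-(3,4-dimethoxyphenyl)-3-[(3,4-dimethoxybenzyl)oxy]-1-hydroxypropan-2-one, via veratryloxymethyllithium 9 (not isolated)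
Conditions: 8, n-BuLi, THF, −78 °C; then 5 premixed with i-PrMgCl (1.0 equiv, THF, −40 °C), −78 °C; aq. NH4Cl, −78 °C
Reagents that add atoms: none
Why: Tin–lithium exchange at −78 °C gives the α-alkoxymethyllithium 9 before [1,2]-Wittig rearrangement can set in, and 9 adds once to the Weinreb amide (chelated tetrahedral intermediate, ketone released only on quench), while the magnesium alkoxide made beforehand from the hydroxyl saves a second equivalent of 9 and protects the α-C–H, so that the C4 configuration should be kept.

**Step 6**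
Reactants: 10 (R)-1-(3,4-dimethoxyphenyl)-3-[(3,4-dimethoxybenzyl)oxy]-1-hydroxypropan-2-one
Product: 12 (4S,5R)-4-{[(3,4-dimethoxybenzyl)oxy]methyl}-5-(3,4-dimethoxyphenyl)-4-hydroxyoxolan-2-one (aryl cis to the hydroxyl), via open-chain aldol adduct 11 (not isolated)
Conditions: LiN(i-Pr)2, EtOAc (3 equiv each), THF, −78 °C; 10, −78 to 0 °C; aq. NH4Cl; then PPTS (cat.), CH2Cl2, rt
Reagents that add atoms: ethyl acetate CC(=O)OCC
Why: Aldol addition of a lithium ester enolate under chelation control, in which the first equivalent turns the C4 hydroxyl into a lithium alkoxide that holds the ketone oxygen in a five-membered chelate (the ether oxygen on C3 cannot compete with this covalently bound alkoxide) and the next attacks C3a on the face of the C4 hydrogen, anti to the aryl group, which sets C3a (S) with its oxygen cis to the aryl group; the C4 oxygen then closes the γ-lactone (ring B) on the ethyl ester.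

**Step 7**
Reactants: 12 (4S,5R)-4-{[(3,4-dimethoxybenzyl)oxy]methyl}-5-(3,4-dimethoxyphenyl)-4-hydroxyoxolan-2-one
Product: 13 (4S,5R)-4-{[(3,4-dimethoxybenzyl)oxy]methyl}-5-(3,4-dimethoxyphenyl)-4-(triethylsilyloxy)oxolan-2-one
Conditions: Et3SiOTf, 2,6-lutidine, CH2Cl2, −78 to 0 °C
Reagents that add atoms: triethylsilyl trifluoromethanesulfonate CC[Si](CC)(CC)OS(=O)(=O)C(F)(F)F
Why: Silylation with a silyl triflate and a hindered pyridine base reaches the tertiary alcohol and masks the hydroxyl, which would otherwise intercept or redirect the carbenoid of step 9.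

**Step 8**
Reactants: 13 (4S,5R)-4-{[(3,4-dimethoxybenzyl)oxy]methyl}-5-(3,4-dimethoxyphenyl)-4-(triethylsilyloxy)oxolan-2-one
Product: 15 (4S,5R)-3-diazo-4-{[(3,4-dimethoxybenzyl)oxy]methyl}-5-(3,4-dimethoxyphenyl)-4-(triethylsilyloxy)oxolan-2-one, via 3-trifluoroacetyl lactone 14 (not isolated)
Conditions: LiN(SiMe3)2, THF, −78 °C; CF3CO2CH2CF3, −78 °C; aq. HCl work-up; then MsN3, Et3N, H2O, MeCN, rt
Reagents that add atoms: methanesulfonyl azide CS(=O)(=O)N=[N+]=[N-]
Why: Detrifluoroacetylative diazo transfer (Regitz-type diazo transfer with acyl cleavage), in which Claisen-type C-acylation of the lactone enolate at −78 °C, cold enough that loss of the β-silyloxy group should not compete, makes C6a a 1,3-dicarbonyl carbon to which the sulfonyl azide transfers N2 while the trifluoroacetyl group leaves as the N-sulfonyl amide.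

**Step 9**
Reactants: 15 (4S,5R)-3-diazo-4-{[(3,4-dimethoxybenzyl)oxy]methyl}-5-(3,4-dimethoxyphenyl)-4-(triethylsilyloxy)oxolan-2-one
Product: 16 C6 lactone of O-triethylsilyl 1-epi-isogmelinol, (1R,3aS,4R,6aR) in the numbering above, cis-fused, C1 aryl endo and C4 aryl exo
Conditions: Rh2(OAc)4 (2 mol %), CH2Cl2, rt, slow addition of 15
Reagents that add atoms: none
Why: Rh2(OAc)4 expels N2 from the α-diazo lactone and the electrophilic rhodium carbenoid at C6a inserts into a C1–H bond of the veratryl ether through a three-centre, hydride-transfer-like transition state, forming C6a–C1; the closest known reaction type is the dirhodium-catalysed intramolecular 1,5 C–H insertion of α-diazo lactones and esters into ether-activated benzylic C–H bonds to give 2-aryl tetrahydrofurans. Ring A closes as a 1,5-insertion, a five-membered ring made by C–C bond formation. C6a is set by the tether, because C3 hangs from C3a on the face opposite to the silyloxy group, so only the cis-fused bicycle with H-6a cis to the C3a oxygen can form. At C1 either hydrogen can react, and the aryl group is expected to turn away from the carboxylate ligand sphere around rhodium, which lies on the side that becomes the convex face, so the aryl group should end up endo (trans to H-6a) and 16 is drawn as that epimer, to be corrected in step 13. The step needs chemoselectivity for C1–H over a 1,2-shift of C3 from C3a to the carbenoid carbon, over attack on the aryl rings and over ylide formation at O2; the double activation of C1–H by O2 and the electron-rich ring, the absence of hydrogen on C3a, the four-membered ring that an O2 ylide would require, and a silyl ether (a weaker donor than a free hydroxyl, with no acyl group that could migrate) should secure it.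

**Step 10**
Reactants: 16 C6 lactone of O-triethylsilyl 1-epi-isogmelinol
Product: 17 C6 lactol (anomer mixture) of O-triethylsilyl 1-epi-isogmelinol
Conditions: i-Bu2AlH, CH2Cl2, −78 °C; Rochelle salt work-up
Reagents that add atoms: none
Why: Half-reduction of a lactone with i-Bu2AlH, in which the aluminium hemiacetal does not collapse at −78 °C before work-up, so the reduction should stop at the lactol while the silyl ether, aryl ethers and ring A are inert.

**Step 11**
Reactants: 17 C6 lactol of O-triethylsilyl 1-epi-isogmelinol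
Product: 18 O-triethylsilyl 1-epi-isogmelinol, (1R,3aS,4R,6aR)
Conditions: Et3SiH, BF3·OEt2, CH2Cl2, −78 °C, cold quench
Reagents that add atoms: none
Why: Ionic hydrogenation of a lactol, in which BF3·OEt2 ionises the hemiacetal to the cyclic oxocarbenium ion at C6 and Et3SiH delivers hydride, an ionisation that at −78 °C should be much faster than that of the benzylic ethers C1–O2 and C4–O5; no stereocentre is formed.

**Step 12**
Reactants: 18 O-triethylsilyl 1-epi-isogmelinol
Product: 19 1-epi-isogmelinol, (1R,3aS,4R,6aR)
Conditions: Bu4NF, THF, 0 °C to rt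
Reagents that add atoms: none
Why: Fluoride cleaves the Si–O bond of the tertiary silyl ether (strong Si–F bond) under conditions that leave the acid-sensitive benzylic ethers untouched.

**Step 13**
Reactants: 19 1-epi-isogmelinol
Product: 20 isogmelinol, (1S,3aS,4R,6aR)
Conditions: CSA (0.2 equiv), CH2Cl2, rt, to equilibrium; recovered 19 resubmitted
Reagents that add atoms: none
Why: Acid-catalysed epimerisation of a benzylic ether carbon, in which reversible ionisation of C1–O2 gives the dimethoxybenzyl cation stabilised by the para-methoxy group and the C3 hydroxyl recloses ring A from either face, so the equilibrium should favour the aryl group on the convex face (exo), while C4 should hold because a cation there would sit next to the oxygen-bearing C3a; the preference for exo is expected to be moderate, hence the recycling.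

**Compound list**

1 | veratrole (1,2-dimethoxybenzene) | COc1ccccc1OC | starting material
2 | ethyl chlorooxoacetate | CCOC(=O)C(=O)Cl | starting material
3 | ethyl 2-(3,4-dimethoxyphenyl)-2-oxoacetate | CCOC(=O)C(=O)c1ccc(OC)c(OC)c1 | intermediate
4 | ethyl (R)-2-(3,4-dimethoxyphenyl)-2-hydroxyacetate | COc1ccc([C@@H](O)C(=O)OCC)cc1OC | intermediate
5 | (R)-2-(3,4-dimethoxyphenyl)-2-hydroxy-N-methoxy-N-methylacetamide | COc1ccc([C@@H](O)C(=O)N(C)OC)cc1OC | intermediate
6 | 3,4-dimethoxybenzyl alcohol | COc1ccc(CO)cc1OC | starting material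
7 | tributyl(iodomethyl)stannane | CCCC[Sn](CCCC)(CCCC)CI | starting material
8 | tributyl{[(3,4-dimethoxybenzyl)oxy]methyl}stannane | CCCC[Sn](CCCC)(CCCC)COCc1ccc(OC)c(OC)c1 | intermediate
9 | {[(3,4-dimethoxybenzyl)oxy]methyl}lithium | [Li]COCc1ccc(OC)c(OC)c1 | intermediate (not isolated)
10 | (R)-1-(3,4-dimethoxyphenyl)-3-[(3,4-dimethoxybenzyl)oxy]-1-hydroxypropan-2-one | COc1ccc([C@@H](O)C(=O)COCc2ccc(OC)c(OC)c2)cc1OC | intermediate
11 | ethyl (3S,4R)-3-{[(3,4-dimethoxybenzyl)oxy]methyl}-4-(3,4-dimethoxyphenyl)-3,4-dihydroxybutanoate | COc1ccc(COC[C@@](O)(CC(=O)OCC)[C@H](O)c2ccc(OC)c(OC)c2)cc1OC | intermediate (not isolated)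
12 | (4S,5R)-4-{[(3,4-dimethoxybenzyl)oxy]methyl}-5-(3,4-dimethoxyphenyl)-4-hydroxyoxolan-2-one | COc1ccc(COC[C@]2(O)[C@@H](c3ccc(OC)c(OC)c3)OC(=O)C2)cc1OC | intermediate
13 | (4S,5R)-4-{[(3,4-dimethoxybenzyl)oxy]methyl}-5-(3,4-dimethoxyphenyl)-4-(triethylsilyloxy)oxolan-2-one | COc1ccc(COC[C@]2(O[Si](CC)(CC)CC)[C@@H](c3ccc(OC)c(OC)c3)OC(=O)C2)cc1OC | intermediate
14 | (4S,5R)-4-{[(3,4-dimethoxybenzyl)oxy]methyl}-5-(3,4-dimethoxyphenyl)-4-(triethylsilyloxy)-3-(trifluoroacetyl)oxolan-2-one | COc1ccc(COC[C@]2(O[Si](CC)(CC)CC)[C@@H](c3ccc(OC)c(OC)c3)OC(=O)C2C(=O)C(F)(F)F)cc1OC | intermediate (not isolated)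
15 | (4S,5R)-3-diazo-4-{[(3,4-dimethoxybenzyl)oxy]methyl}-5-(3,4-dimethoxyphenyl)-4-(triethylsilyloxy)oxolan-2-one | COc1ccc(COC[C@]2(O[Si](CC)(CC)CC)[C@@H](c3ccc(OC)c(OC)c3)OC(=O)C2=[N+]=[N-])cc1OC | intermediate
16 | C6 lactone of O-triethylsilyl 1-epi-isogmelinol (C1 aryl endo, C4 aryl exo, cis-fused) | COc1ccc([C@@H]2OC[C@]3(O[Si](CC)(CC)CC)[C@@H](c4ccc(OC)c(OC)c4)OC(=O)[C@H]23)cc1OC | intermediate
17 | C6 lactol of O-triethylsilyl 1-epi-isogmelinol (anomer mixture) | COc1ccc([C@@H]2OC[C@]3(O[Si](CC)(CC)CC)[C@@H](c4ccc(OC)c(OC)c4)OC(O)[C@H]23)cc1OC | intermediate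
18 | O-triethylsilyl 1-epi-isogmelinol | COc1ccc([C@@H]2OC[C@]3(O[Si](CC)(CC)CC)[C@@H](c4ccc(OC)c(OC)c4)OC[C@H]23)cc1OC | intermediate
19 | 1-epi-isogmelinol | COc1ccc([C@@H]2OC[C@]3(O)[C@@H](c4ccc(OC)c(OC)c4)OC[C@H]23)cc1OC | intermediate
20 | isogmelinol | COc1ccc([C@H]2OC[C@]3(O)[C@@H](c4ccc(OC)c(OC)c4)OC[C@H]23)cc1OC | target

**Step count**

Total: 13 steps. Longest linear sequence: 12 steps (steps 1–3 and 5–13; step 4 is the side branch).

**Steps most likely to fail, with fallbacks**

Step 9 (carbenoid C–H insertion). The carbenoid may be diverted before it reaches C1–H, by a 1,2-shift of the alkoxymethyl carbon C3 from the oxygenated C3a to C6a (leading to a silyloxy butenolide) or by attack on an aryl ring. The fallback sets out from 13 and makes the C6a–C1 bond by aldol addition and ring A by cation cyclisation. Deprotonation of 13 (LiN(SiMe3)2, THF, −78 °C) and addition of 3,4-dimethoxybenzaldehyde should give the C6a (aryl)hydroxymethyl lactone F1, the aldehyde entering on the face of the C3 arm, away from the silyloxy and C4 aryl groups. BF3·OEt2 with pentamethylbenzene in CH2Cl2 at −40 °C then ionises the benzylic alcohol, O2 closes ring A and the dimethoxybenzyl group is lost to the scavenger (debenzylative cycloetherification), which should give mainly the C1-exo lactone F2. Treatment as in steps 10, 11 and 12 leads through the lactol F3 and the silyl ether F4 to 20, where the fallback rejoins the route without step 13; it would therefore also serve if the equilibrium of step 13 lay unfavourably.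

Step 8 (diazo transfer). The lactone enolate of 13 may expel triethylsilanolate from C3a (β-elimination to a butenolide) faster than it is acylated. The fallback sets out from 10 and brings in the diazo carbon together with C6a and C6 by an aldol-type addition of lithiated ethyl diazoacetate (N2CHCO2Et, LiN(i-Pr)2, 3 equiv, THF, −78 °C), again through the lithium alkoxide chelate, to give the diazo diol ester F5. This is lactonised through the C4 alkoxide on warming to 0 °C (or with DBU in CH2Cl2) to the 3-diazo-4-hydroxy lactone F6, and silylation (Et3SiOTf, 2,6-lutidine, CH2Cl2, −78 °C) rejoins the route at 15 without any enolate of a β-silyloxy lactone.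

Step 11 (lactol deoxygenation). BF3·OEt2 may also ionise the electron-rich benzylic ether bonds C1–O2 or C4–O5, so that the silane opens a ring or C4 is scrambled. The fallback sets out from 16 and avoids the Lewis acid. LiAlH4 (THF, 0 °C) reduces the lactone to the diol F7, the primary C6 hydroxyl is sulfonylated selectively (TsCl, pyridine, 0 °C) to the monotosylate F8, and NaH in THF closes ring B by 5-exo-tet Williamson etherification through the C4 alkoxide, with retention at C4, to rejoin the route at 18.

**Further compounds**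

F1 | step 9 | (4S,5R)-4-{[(3,4-dimethoxybenzyl)oxy]methyl}-3-[(3,4-dimethoxyphenyl)(hydroxy)methyl]-5-(3,4-dimethoxyphenyl)-4-(triethylsilyloxy)oxolan-2-one (C6a as in 16, carbinol epimers) | COc1ccc(COC[C@]3(O[Si](CC)(CC)CC)[C@@H](c4ccc(OC)c(OC)c4)OC(=O)[C@@H]3C(O)c2ccc(OC)c(OC)c2)cc1OC
F2 | step 9 | C6 lactone of O-triethylsilyl isogmelinol (C1 aryl exo) | COc1ccc([C@H]2OC[C@]3(O[Si](CC)(CC)CC)[C@@H](c4ccc(OC)c(OC)c4)OC(=O)[C@H]23)cc1OC
F3 | step 9 | C6 lactol of O-triethylsilyl isogmelinol (anomer mixture) | COc1ccc([C@H]2OC[C@]3(O[Si](CC)(CC)CC)[C@@H](c4ccc(OC)c(OC)c4)OC(O)[C@H]23)cc1OC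
F4 | step 9 | O-triethylsilyl isogmelinol | COc1ccc([C@H]2OC[C@]3(O[Si](CC)(CC)CC)[C@@H](c4ccc(OC)c(OC)c4)OC[C@H]23)cc1OC
F5 | step 8 | ethyl (3S,4R)-2-diazo-3-{[(3,4-dimethoxybenzyl)oxy]methyl}-4-(3,4-dimethoxyphenyl)-3,4-dihydroxybutanoate | COc1ccc(COC[C@@](O)(C(=[N+]=[N-])C(=O)OCC)[C@H](O)c2ccc(OC)c(OC)c2)cc1OC
F6 | step 8 | (4S,5R)-3-diazo-4-{[(3,4-dimethoxybenzyl)oxy]methyl}-5-(3,4-dimethoxyphenyl)-4-hydroxyoxolan-2-one | COc1ccc(COC[C@]2(O)[C@@H](c3ccc(OC)c(OC)c3)OC(=O)C2=[N+]=[N-])cc1OC
F7 | step 11 | ring A diol: (R)-(3,4-dimethoxyphenyl)[(3S,4R,5R)-5-(3,4-dimethoxyphenyl)-4-(hydroxymethyl)-3-(triethylsilyloxy)oxolan-3-yl]methanol | COc1ccc([C@@H]2OC[C@](O[Si](CC)(CC)CC)([C@H](O)c3ccc(OC)c(OC)c3)[C@@H]2CO)cc1OC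
F8 | step 11 | primary p-toluenesulfonate of F7 | COc1ccc([C@@H]2OC[C@](O[Si](CC)(CC)CC)([C@H](O)c3ccc(OC)c(OC)c3)[C@@H]2COS(=O)(=O)c2ccc(C)cc2)cc1OC
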